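Retrosynthetic cuts, in order: the two hydrogens on Cα–Cβ (back to a chalcone, then to a flavanone by joining one flanking oxygen to Cβ); the ring-B C3–CH2 prenyl bond (ortho-Claisen of a 1,1-dimethylallyl ether); the two hydrogens on chroman C3–C4; then chroman C4–C4a and O1–C2 together. This leaves naringenin and a C5 propargyl unit.
Enabling feature: in the benzene ring of the chroman, the acyl-bearing C6 lies between C5-OH and C7-OH, which become equivalent once the three-carbon chain is open, while the pyran oxygen O1 (on C8a) is para to C6. Tying either flanking oxygen to Cβ in a flavanone ring C, with the other chelated to the ketone, leaves only the para oxygen free to carry the propargyl group and close the pyran.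
Forward: naringenin already holds rings A and B and the temporary ring C. O7-propargylation and a thermal cascade close the dimethylpyran, the only ring that is built, and neutral hydrogenation turns it into the chroman.
Ring C stays closed and shields ring A while ring B is O-tert-prenylated and rearranged. Base then opens ring C, and a rhodium catalyst hydrogenates the chalcone alkene without touching the prenyl group.
Stereochemistry: the target has no stereocentre and no stereogenic double bond. Flavanone C2 is a passenger that disappears on ring opening.

Key step: step 2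

Remark: because the target is achiral, "single enantiomer" sets no task. C2 of the flavanone intermediates is drawn (S) as in natural naringenin, racemic naringenin serves equally, and erosion at C2 under base or heat has no consequence.

Step 1
Reactants: 1 (S)-naringenin; 2 3-chloro-3-methylbut-1-yne
Product: 3 (S)-naringenin 7-O-(1,1-dimethylpropargyl) ether
Conditions: 2 (1.1 equiv), CuCl (2 mol %), DBU (1.05 equiv), MeCN, 0 °C → rt
Reagents that add atoms: none
Why: Copper-catalysed propargylic substitution of a tertiary propargyl chloride by a phenoxide: with about one equivalent of base only the 7-OH, a vinylogous acid para to the carbonyl-bearing C4a, is ionised (5-OH is chelated to C4=O and 4'-OH is clearly less acidic), so O7 alone captures the copper-activated propargyl unit at its tertiary carbon, and the short, cold exposure to DBU leaves ring C closed.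

Step 2
Reactants: 3 (S)-naringenin 7-O-(1,1-dimethylpropargyl) ether
Product: 7 (2S)-5,4'-dihydroxy-6'',6''-dimethylpyrano[2'',3'':7,8]flavanone (pyran O on C7 and pyran CH= on C8), via allenyl dienone 4 (not isolated), via 8-allenylphenol 5 (not isolated), via ortho-quinone methide 6 (not isolated)
Conditions: PhNEt2, 170 °C, Ar; dilute HCl wash
Reagents that add atoms: none
Why: Heating triggers an aromatic propargyl Claisen [3,3] shift from O7 to C8 that forms the C8–CH bond (the future chroman C4a–C4 bond) and gives allenyl dienone 4, which enolises to allenylphenol 5. A 1,5-hydrogen shift from the new 7-OH to the central allene carbon then gives the (Z)-ortho-quinone methide 6, and a thermally allowed disrotatory oxa-6π electrocyclisation joins O7 to the CMe2 terminus (the future O1–C2 bond), closing the six-membered 2H-pyran. The closest known reaction type is the thermal conversion of aryl 1,1-dimethylpropargyl ethers into 2,2-dimethyl-2H-chromenes, which the gem-dimethyl group accelerates. No lasting stereocentre is made: the sp3 C8 of 4 is flattened on enolisation and C2 is a bystander. The selectivity that matters is which oxygen closes the ring, and the substrate secures it, since next to C8 the only other oxygen is O1, locked in ring C, and next to C6 it is the 5-OH, held in a hydrogen bond to C4=O, while the migrating hydrogen sits on O7. Site selectivity between C8 and C6 is not required, because a C6 (linear) isomer would pass through steps 3 to 6 in the same way and open in step 7 to the same chalcone 16.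

Step 3
Reactants: 7 (2S)-5,4'-dihydroxy-6'',6''-dimethylpyrano[2'',3'':7,8]flavanone
Product: 8 (2S)-5,4'-dihydroxy-6'',6''-dimethyl-4'',5''-dihydropyrano[2'',3'':7,8]flavanone
Conditions: H2 (1 atm), 10% Pd/C, EtOAc, rt, stopped after one equivalent of H2
Reagents that add atoms: none
Why: Heterogeneous catalytic hydrogenation: the cis-disubstituted styrene-type alkene of the 2H-pyran is saturated over Pd/C in a neutral aprotic solvent well before the chelated aryl ketone or the benzylic C2–O1 bond can react, so ring C stays closed and no alkene remains that could interfere later.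

Step 4
Reactants: 9 2-methylbut-3-en-2-ol
Product: 11 tert-butyl 2-methylbut-3-en-2-yl carbonate, via lithium 2-methylbut-3-en-2-olate 10 (not isolated)
Conditions: n-BuLi (1.0 equiv), THF, −78 → 0 °C; Boc2O, 0 °C → rt; H2O quench
Reagents that add atoms: di-tert-butyl dicarbonate, CC(C)(C)OC(=O)OC(=O)OC(C)(C)C
Why: O-acylation of a tertiary lithium alkoxide with Boc2O, the usual entry to tertiary allylic tert-butyl carbonates, in which the preformed alkoxide 10 makes up for the low nucleophilicity of the hindered alcohol.

Step 5
Reactants: 8 (2S)-5,4'-dihydroxy-6'',6''-dimethyl-4'',5''-dihydropyrano[2'',3'':7,8]flavanone; 11 tert-butyl 2-methylbut-3-en-2-yl carbonate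
Product: 12 4'-O-(2-methylbut-3-en-2-yl) ether of 8
Conditions: 11 (1.5 equiv), Pd(PPh3)4 (3 mol %), THF, 0 °C
Reagents that add atoms: none
Why: Palladium-catalysed decarboxylative allylic etherification (Tsuji–Trost type): ionisation of 11 releases CO2 and tert-butoxide, which deprotonates the only unchelated phenol (4'-OH; of the ring-A oxygens one is O1 of ring C and the other is hydrogen-bonded to C4=O), and at low temperature the phenoxide attacks the more substituted terminus of the 1,1-dimethyl-π-allyl complex to give the tertiary ether.

Step 6
Reactants: 12 4'-O-(2-methylbut-3-en-2-yl) ether of 8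
Product: 14 (2S)-5,4'-dihydroxy-3'-(3-methylbut-2-enyl)-6'',6''-dimethyl-4'',5''-dihydropyrano[2'',3'':7,8]flavanone, via ortho-dienone 13 (not isolated)
Conditions: o-xylene, 130 °C, Ar
Reagents that add atoms: none
Why: Aromatic Claisen rearrangement: the chair-like [3,3] shift moves the allyl unit with inversion from O4' to the ortho carbon, so the tertiary ether becomes a 3-methylbut-2-enyl group, dienone 13 rearomatises by enolisation, the two ortho positions are equivalent, and the weak tertiary C–O bond lets the reaction run at a temperature the flavanone tolerates.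

Step 7
Reactants: 14 (2S)-5,4'-dihydroxy-3'-(3-methylbut-2-enyl)-6'',6''-dimethyl-4'',5''-dihydropyrano[2'',3'':7,8]flavanone
Product: 16 (E)-1-(5,7-dihydroxy-2,2-dimethylchroman-6-yl)-3-[4-hydroxy-3-(3-methylbut-2-enyl)phenyl]prop-2-en-1-one, via chalcone tripotassium salt 15 (not isolated)
Conditions: KOH (25% aq)/EtOH, Ar, rt → 40 °C; poured into ice-cold 2 M HCl, rapid EtOAc extraction at 0 °C
Reagents that add atoms: none
Why: E1cB retro-oxa-Michael opening, the standard base opening of 5-hydroxyflavanones: hydroxide ionises the phenols and deprotonates C3, the enolate expels the O1 phenoxide and erases C2, the equilibrium is drawn to the open (E)-chalcone as its triphenolate 15, and fast cold acidification past the pH window of re-closure should deliver neutral 16, as in the known preparation of 2',6'-dihydroxychalcones from their flavanones.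

Step 8
Reactants: 16 (E)-1-(5,7-dihydroxy-2,2-dimethylchroman-6-yl)-3-[4-hydroxy-3-(3-methylbut-2-enyl)phenyl]prop-2-en-1-one
Product: 17 1-(5,7-dihydroxy-2,2-dimethylchroman-6-yl)-3-[4-hydroxy-3-(3-methylbut-2-enyl)phenyl]propan-1-one (target)
Conditions: H2 (4 bar), RhCl(PPh3)3 (5 mol %), degassed THF–t-BuOH 1:1, rt → 40 °C
Reagents that add atoms: none
Why: Homogeneous hydrogenation with Wilkinson's catalyst, which binds and reduces the 1,2-disubstituted enone alkene but is practically inert towards the trisubstituted prenyl alkene, the ketone and the arenes, while the neutral medium keeps 16 from re-closing, and any flavanone that does form can be returned to step 7.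

Compound list
1 | (S)-naringenin | O=C1C[C@@H](c2ccc(O)cc2)Oc2cc(O)cc(O)c12 | starting material
2 | 3-chloro-3-methylbut-1-yne | CC(C)(Cl)C#C | starting material
3 | (S)-naringenin 7-O-(1,1-dimethylpropargyl) ether | C#CC(C)(C)Oc1cc(O)c2C(=O)C[C@@H](c3ccc(O)cc3)Oc2c1 | intermediate
4 | allenyl dienone: C7 ketone, sp3 C8 bearing H and a 3-methylbuta-1,2-dienyl group | O=C1C[C@@H](c2ccc(O)cc2)OC2=C1C(O)=CC(=O)C2C=C=C(C)C | intermediate
5 | (S)-8-(3-methylbuta-1,2-dienyl)naringenin | O=C1C[C@@H](c2ccc(O)cc2)Oc2c1c(O)cc(O)c2C=C=C(C)C | intermediate
6 | (Z)-ortho-quinone methide: C7 ketone, exocyclic C8=CH–CH=CMe2 with the isobutenyl arm syn to C7=O | O=C1C[C@@H](c2ccc(O)cc2)OC2=C1C(O)=CC(=O)/C2=C\C=C(C)C | intermediate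
7 | (2S)-5,4'-dihydroxy-6'',6''-dimethylpyrano[2'',3'':7,8]flavanone | O=C1C[C@@H](c2ccc(O)cc2)Oc2c1c(O)cc1OC(C)(C)C=Cc12 | intermediate
8 | (2S)-5,4'-dihydroxy-6'',6''-dimethyl-4'',5''-dihydropyrano[2'',3'':7,8]flavanone | O=C1C[C@@H](c2ccc(O)cc2)Oc2c1c(O)cc1OC(C)(C)CCc12 | intermediate
9 | 2-methylbut-3-en-2-ol | CC(C)(O)C=C | starting material
10 | lithium 2-methylbut-3-en-2-olate | [Li+].[O-]C(C)(C)C=C | intermediate
11 | tert-butyl 2-methylbut-3-en-2-yl carbonate | C=CC(C)(C)OC(=O)OC(C)(C)C | intermediate
12 | 4'-O-(2-methylbut-3-en-2-yl) ether of 8 | O=C1C[C@@H](c2ccc(OC(C)(C)C=C)cc2)Oc2c1c(O)cc1OC(C)(C)CCc12 | intermediate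
13 | ring-B ortho-dienone: C4' ketone, sp3 C3' bearing H and a 3-methylbut-2-enyl group | O=C1C[C@@H](C2=CC(CC=C(C)C)C(=O)C=C2)Oc2c1c(O)cc1OC(C)(C)CCc12 | intermediate
14 | (2S)-5,4'-dihydroxy-3'-(3-methylbut-2-enyl)-6'',6''-dimethyl-4'',5''-dihydropyrano[2'',3'':7,8]flavanone | O=C1C[C@@H](c2ccc(O)c(CC=C(C)C)c2)Oc2c1c(O)cc1OC(C)(C)CCc12 | intermediate
15 | tripotassium triphenolate of chalcone 16 | CC(C)=CCc1cc(/C=C/C(=O)c2c([O-])cc3c(c2[O-])CCC(C)(C)O3)ccc1[O-].[K+].[K+].[K+] | intermediate
16 | (E)-1-(5,7-dihydroxy-2,2-dimethylchroman-6-yl)-3-[4-hydroxy-3-(3-methylbut-2-enyl)phenyl]prop-2-en-1-one | CC(C)=CCc1cc(/C=C/C(=O)c2c(O)cc3c(c2O)CCC(C)(C)O3)ccc1O | intermediate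
17 | 1-(5,7-dihydroxy-2,2-dimethylchroman-6-yl)-3-[4-hydroxy-3-(3-methylbut-2-enyl)phenyl]propan-1-one | CC(C)=CCc1cc(CCC(=O)c2c(O)cc3c(c2O)CCC(C)(C)O3)ccc1O | target

Total step count: 8. Longest linear sequence: 7 (steps 1, 2, 3, 5, 6, 7, 8 from naringenin); step 4 is a one-step side branch.

Steps most likely to fail

Step 7. The open chalcone may re-close by oxa-Michael addition during acidification, extraction or concentration, so that flavanone comes back instead of 16. The fallback sets out from 14 and traps the open form as it is made. Boiling acetic anhydride with sodium acetate, the classical ring-opening acetylation of flavanones, should give the chalcone triacetate F1, which has no free ortho-hydroxyl and cannot cyclise. Hydrogenation of F1 with Wilkinson's catalyst as in step 8 should give the dihydrochalcone triacetate F2. Methanolysis with catalytic K2CO3 in MeOH at rt removes the three acetates and rejoins the route at 17.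

Step 8. Turnover on the hindered, electron-rich aryl enone may be slow, leaving time for creeping saturation of the prenyl alkene or for ring re-closure. The fallback sets out from 16 and distinguishes the two alkenes by polarity rather than by substitution. Palladium(0)-catalysed conjugate hydride transfer (Pd(PPh3)4, slow addition of Bu3SnH, AcOH, THF, rt) delivers hydride to Cβ and a proton to Cα of the enone only. An isolated alkene cannot take part. This path leads straight to 17, and no new compound is isolated on it (F0).

Step 5. Palladium(0) may re-ionise the tertiary ether, causing drift towards the linear O-prenyl ether or C-allylation of ring A. The fallback sets out from 8 and avoids π-allyl chemistry. Copper-catalysed etherification with 2 under the conditions of step 1 should give the 4'-O-(1,1-dimethylpropargyl) ether F3. Semi-hydrogenation over Lindlar catalyst (H2, quinoline, EtOAc), with no other reducible alkene present, rejoins the route at 12.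

Further compounds
F1 | step 7 | (E)-chalcone triacetate: 16 with all three phenols acetylated | CC(C)=CCc1cc(/C=C/C(=O)c2c(OC(C)=O)cc3c(c2OC(C)=O)CCC(C)(C)O3)ccc1OC(C)=O
F2 | step 7 | dihydrochalcone triacetate: 17 with all three phenols acetylated | CC(C)=CCc1cc(CCC(=O)c2c(OC(C)=O)cc3c(c2OC(C)=O)CCC(C)(C)O3)ccc1OC(C)=O
F0 | step 8 | none | none
F3 | step 5 | 4'-O-(2-methylbut-3-yn-2-yl) ether of 8 | O=C1C[C@@H](c2ccc(OC(C)(C)C#C)cc2)Oc2c1c(O)cc1OC(C)(C)CCc12
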